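**Retrosynthetic overview**

1. Core numbering as in furo[3,2-b]furan-2(3H)-one (O1, C2, C3, C3a, O4, C5, C6, C6a); ring A = oxolane O4–C5–C6–C6a–C3a, ring B = lactone. Last disconnections: phenol from its benzyl ether; ring B (O1–C6a bond) by iodolactonisation of a 2,5-dihydrofuran-2-ylacetate, followed by reduction of the C6–I bond.
2. Ring A is closed first, through the C5–C6 bond: 1,5 C–H insertion of an alkylidene carbene (C6), generated from a methyl ketone at C6a, into the tertiary C5–H bond of a sec-alkyl ether, with retention.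
3. Enabling feature: C5 is a fully substituted carbon on the ring A oxygen O4 and lies 1,5 to C6 across O4–C3a–C6a, while C6a carries a methyl group. C5 can therefore enter as the stereodefined tertiary alpha-oxy C–H of an (S)-alkan-2-yl ether, and C6=C6a as the carbene of an acyclic methyl ketone.
4. The ketone comes from an Evans glycolate alkylation (sets C3a) of an alkoxyacetic acid made by Williamson etherification.
5. The (S)-carbinol comes from (S)-propylene oxide and an arylundecyl Grignard reagent, itself from a B-alkyl Suzuki coupling. Order of ring formation: ring A (step 8), then ring B (step 9).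

Key step: step 8

Remark: in the step names R*O stands for the {[(2S)-14-[4-(benzyloxy)phenyl]tetradecan-2-yl]oxy} group (full names are in the compound list). Organomagnesium steps are taken to be quenched with aqueous NH4Cl, so magnesium leaves as its bromide chloride salt.

**Route**

Step 1
Reactants: 1 11-bromoundec-1-ene; 2 1-(benzyloxy)-4-bromobenzene
Product: 4 1-(benzyloxy)-4-(11-bromoundecyl)benzene, via B-(11-bromoundecyl)-9-BBN 3 (not isolated)
Conditions: 9-BBN, THF, 0 °C → rt; then 2, PdCl2(dppf) (3 mol %), aq K3PO4, THF/DMF, 60 °C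
Reagents that add atoms: none
Why: B-alkyl Suzuki–Miyaura coupling: 9-BBN hydroborates the terminal alkene at the terminal carbon and the alkylborane 3 couples with the aryl bromide, while the primary alkyl bromide does not add to the dppf-bound zerovalent palladium and should survive as the Grignard handle; no stereocentre is formed.

Step 2
Reactants: 4 1-(benzyloxy)-4-(11-bromoundecyl)benzene; 5 (S)-propylene oxide
Product: 7 (2S)-14-[4-(benzyloxy)phenyl]tetradecan-2-ol, via arylundecylmagnesium bromide 6 (not isolated)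
Conditions: Mg, THF, 45 °C; then CuI (10 mol %), 5, −30 → 0 °C; aq NH4Cl
Reagents that add atoms: none
Why: Copper-catalysed Grignard opening of a terminal epoxide (SN2 at the CH2 carbon): the stereocentre of (S)-propylene oxide is not touched, so the carbinol should be (S).

Step 3
Reactants: 7 (2S)-14-[4-(benzyloxy)phenyl]tetradecan-2-ol; 8 bromoacetic acid
Product: 9 2-(R*O)acetic acid
Conditions: NaH (3 equiv), THF, 0 °C; then 8, reflux; aq HCl work-up
Reagents that add atoms: none
Why: Williamson ether synthesis: the sodium alkoxide displaces bromide from sodium bromoacetate at a primary carbon, and because the carbinol C–O bond is not broken the (S) centre is retained.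

Step 4
Reactants: 9 2-(R*O)acetic acid; 10 (4R)-4-benzyl-1,3-oxazolidin-2-one
Product: 12 (4R)-4-benzyl-3-[2-(R*O)acetyl]-1,3-oxazolidin-2-one, via mixed pivalic anhydride 11 (not isolated)
Conditions: PivCl, Et3N, THF, −20 °C; then LiCl, 10, −20 °C → rt
Reagents that add atoms: none
Why: N-Acylation of the Evans oxazolidinone through the mixed pivalic anhydride (LiCl/Et3N activation), attack occurring at the less hindered alkoxyacetyl carbonyl; no new stereocentre is formed.

Step 5
Reactants: 12 (4R)-4-benzyl-3-[2-(R*O)acetyl]-1,3-oxazolidin-2-one; 13 tert-butyl bromoacetate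
Product: 15 tert-butyl (3S)-4-[(4R)-4-benzyl-2-oxo-1,3-oxazolidin-3-yl]-4-oxo-3-(R*O)butanoate, via sodium Z-enolate 14 (not isolated)
Conditions: NaN(SiMe3)2, THF, −78 °C; then 13, −78 → −45 °C
Reagents that add atoms: none
Why: Evans asymmetric alkylation of a glycolate imide: the chelated sodium (Z)-enolate is alkylated by the reactive alpha-bromo ester on the face opposite the benzyl group of the (4R)-auxiliary, which should set the (3S) centre (the future C3a).

Step 6
Reactants: 15 tert-butyl (3S)-4-[(4R)-4-benzyl-2-oxo-1,3-oxazolidin-3-yl]-4-oxo-3-(R*O)butanoate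
Product: 16 tert-butyl (3S)-4-[methoxy(methyl)amino]-4-oxo-3-(R*O)butanoate
Conditions: MeONHMe·HCl, AlMe3, CH2Cl2, −10 → 0 °C
Reagents that add atoms: N,O-dimethylhydroxylamine hydrochloride, CNOC.Cl
Why: Weinreb transamination of the imide with the aluminium amide made from AlMe3 and MeONHMe·HCl, exocyclic cleavage being helped by chelation to the alpha-alkoxy group; the tert-butyl ester is inert to this reagent and the alpha centre is not enolised.

Step 7
Reactants: 16 tert-butyl (3S)-4-[methoxy(methyl)amino]-4-oxo-3-(R*O)butanoate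
Product: 17 tert-butyl (3S)-4-oxo-3-(R*O)pentanoate
Conditions: MeMgBr, THF, −20 → 0 °C; aq NH4Cl
Reagents that add atoms: methylmagnesium bromide, C[Mg]Br
Why: Weinreb ketone synthesis: the chelated tetrahedral intermediate stops the addition at the ketone stage and the hindered tert-butyl ester does not react below 0 °C, so the C3a centre is untouched.

Step 8
Reactants: 17 tert-butyl (3S)-4-oxo-3-(R*O)pentanoate
Product: 21 tert-butyl 2-[(2S,5S)-5-{12-[4-(benzyloxy)phenyl]dodecyl}-3,5-dimethyl-2,5-dihydrofuran-2-yl]acetate, via lithium diazo silyl alkoxide 18 (not isolated), via 1-diazoalkene 19 (not isolated), via alkylidene carbene 20 (not isolated)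
Conditions: TMSCHN2, n-BuLi, THF, −78 °C; then 17 (dilute), −78 °C → rt
Reagents that add atoms: (trimethylsilyl)diazomethane, C[Si](C)(C)C=[N+]=[N-]
Why: Lithiated TMS-diazomethane adds to the methyl ketone, the alkoxide 18 loses Me3SiOLi in a Peterson-type elimination to give the 1-diazoalkene 19, and loss of N2 gives the free singlet alkylidene carbene 20, whose carbene carbon (the future C6) inserts into the C–H bond five atoms away; the closest known reaction type is the alkylidene carbene 1,5 C–H insertion that converts alpha-alkoxy ketones into 2,5-dihydrofurans with this reagent. Ring A closes by a concerted three-centre insertion through a five-membered cyclic transition state, the normal ring size for alkylidene carbenes. The new C5 stereocentre is controlled by the (S)-carbinol centre made in step 2: the insertion is concerted and goes with retention, so C6 takes the place of the hydrogen and the quaternary centre should form as a single configuration. The step needs 1,5-insertion to win over 1,2-shift to an alkyne, over attack of the alkoxide 18 on the ester and over enolisation of the ketone toward C3a. The substrate secures this because the only C–H bond in 1,5 position is tertiary and alpha to the ether oxygen (the most reactive class), dialkyl alkylidene carbenes rearrange slowly, the tert-butyl ester is hindered, and addition at −78 °C should be faster than deprotonation. The product carries the C6=C6a alkene next to the C3a acetate arm, which is what ring B needs.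

Step 9
Reactants: 21 tert-butyl 2-[(2S,5S)-5-{12-[4-(benzyloxy)phenyl]dodecyl}-3,5-dimethyl-2,5-dihydrofuran-2-yl]acetate
Product: 22 (3aS,5S,6R,6aR)-5-{12-[4-(benzyloxy)phenyl]dodecyl}-6-iodo-5,6a-dimethyltetrahydrofuro[3,2-b]furan-2(3H)-one
Conditions: I2, NaHCO3, MeCN, 0 °C → rt, dark
Reagents that add atoms: iodine, II
Why: Iodolactonisation with loss of the tert-butyl group as isobutene: iodonium formation is reversible on both faces, but the ester carbonyl can reach C6a (5-exo, Markovnikov) only on the face that carries its own CH2 tether at C3a, so ring B should close cis-fused and set C6a relative to C3a, with iodine anti on C6.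

Step 10
Reactants: 22 (3aS,5S,6R,6aR)-5-{12-[4-(benzyloxy)phenyl]dodecyl}-6-iodo-5,6a-dimethyltetrahydrofuro[3,2-b]furan-2(3H)-one
Product: 23 (3aS,5S,6aS)-5-{12-[4-(benzyloxy)phenyl]dodecyl}-5,6a-dimethyltetrahydrofuro[3,2-b]furan-2(3H)-one
Conditions: Bu3SnH, AIBN (cat.), toluene, 80 °C
Reagents that add atoms: none
Why: Radical dehalogenation with tin hydride (chain reaction): the secondary C6 radical should be trapped by Bu3SnH faster than it can fragment, which removes the C6 stereocentre and leaves the other three untouched.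

Step 11
Reactants: 23 (3aS,5S,6aS)-5-{12-[4-(benzyloxy)phenyl]dodecyl}-5,6a-dimethyltetrahydrofuro[3,2-b]furan-2(3H)-one
Product: 24 plakortone N
Conditions: H2 (1 atm), 10% Pd/C, EtOAc, rt
Reagents that add atoms: none
Why: Hydrogenolysis of the aryl benzyl ether over Pd/C under neutral conditions; the lactone and the tertiary C–O bonds of the bicycle are not benzylic and should survive.

**Compound list**

1 | 11-bromoundec-1-ene | C=CCCCCCCCCCBr | starting material
2 | 1-(benzyloxy)-4-bromobenzene | Brc1ccc(OCc2ccccc2)cc1 | starting material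
3 | 9-(11-bromoundecyl)-9-borabicyclo[3.3.1]nonane | BrCCCCCCCCCCCB1C2CCCC1CCC2 | intermediate
4 | 1-(benzyloxy)-4-(11-bromoundecyl)benzene | BrCCCCCCCCCCCc1ccc(OCc2ccccc2)cc1 | intermediate
5 | (S)-propylene oxide [(2S)-2-methyloxirane] | C[C@H]1CO1 | starting material
6 | {11-[4-(benzyloxy)phenyl]undecyl}magnesium bromide | Br[Mg]CCCCCCCCCCCc1ccc(OCc2ccccc2)cc1 | intermediate
7 | (2S)-14-[4-(benzyloxy)phenyl]tetradecan-2-ol | C[C@H](O)CCCCCCCCCCCCc1ccc(OCc2ccccc2)cc1 | intermediate
8 | bromoacetic acid | OC(=O)CBr | starting material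
9 | 2-{[(2S)-14-[4-(benzyloxy)phenyl]tetradecan-2-yl]oxy}acetic acid | C[C@H](OCC(=O)O)CCCCCCCCCCCCc1ccc(OCc2ccccc2)cc1 | intermediate
10 | (4R)-4-benzyl-1,3-oxazolidin-2-one | O=C1N[C@H](Cc2ccccc2)CO1 | starting material
11 | 2-{[(2S)-14-[4-(benzyloxy)phenyl]tetradecan-2-yl]oxy}acetic 2,2-dimethylpropanoic anhydride | C[C@H](OCC(=O)OC(=O)C(C)(C)C)CCCCCCCCCCCCc1ccc(OCc2ccccc2)cc1 | intermediate
12 | (4R)-4-benzyl-3-(2-{[(2S)-14-[4-(benzyloxy)phenyl]tetradecan-2-yl]oxy}acetyl)-1,3-oxazolidin-2-one | C[C@H](OCC(=O)N1[C@H](Cc2ccccc2)COC1=O)CCCCCCCCCCCCc1ccc(OCc2ccccc2)cc1 | intermediate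
13 | tert-butyl bromoacetate | CC(C)(C)OC(=O)CBr | starting material
14 | sodium (Z)-enolate of 12 (alkoxy group cis to the enolate oxygen) | C[C@H](O/C=C(\[O-])N1[C@H](Cc2ccccc2)COC1=O)CCCCCCCCCCCCc1ccc(OCc2ccccc2)cc1.[Na+] | intermediate
15 | tert-butyl (3S)-4-[(4R)-4-benzyl-2-oxo-1,3-oxazolidin-3-yl]-3-{[(2S)-14-[4-(benzyloxy)phenyl]tetradecan-2-yl]oxy}-4-oxobutanoate | C[C@H](O[C@@H](CC(=O)OC(C)(C)C)C(=O)N1[C@H](Cc2ccccc2)COC1=O)CCCCCCCCCCCCc1ccc(OCc2ccccc2)cc1 | intermediate
16 | tert-butyl (3S)-3-{[(2S)-14-[4-(benzyloxy)phenyl]tetradecan-2-yl]oxy}-4-[methoxy(methyl)amino]-4-oxobutanoate | C[C@H](O[C@@H](CC(=O)OC(C)(C)C)C(=O)N(C)OC)CCCCCCCCCCCCc1ccc(OCc2ccccc2)cc1 | intermediate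
17 | tert-butyl (3S)-3-{[(2S)-14-[4-(benzyloxy)phenyl]tetradecan-2-yl]oxy}-4-oxopentanoate | C[C@H](O[C@@H](CC(=O)OC(C)(C)C)C(C)=O)CCCCCCCCCCCCc1ccc(OCc2ccccc2)cc1 | intermediate
18 | lithium alkoxide adduct: tert-butyl (3S)-5-diazo-4-methyl-4-oxido-5-(trimethylsilyl)-3-{[(2S)-14-[4-(benzyloxy)phenyl]tetradecan-2-yl]oxy}pentanoate, lithium salt (C4 configuration not defined) | C[C@H](O[C@@H](CC(=O)OC(C)(C)C)C(C)([O-])C(=[N+]=[N-])[Si](C)(C)C)CCCCCCCCCCCCc1ccc(OCc2ccccc2)cc1.[Li+] | intermediate
19 | tert-butyl (3S)-5-diazo-4-methyl-3-{[(2S)-14-[4-(benzyloxy)phenyl]tetradecan-2-yl]oxy}pent-4-enoate | C[C@H](O[C@@H](CC(=O)OC(C)(C)C)C(C)=C=[N+]=[N-])CCCCCCCCCCCCc1ccc(OCc2ccccc2)cc1 | intermediate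
20 | alkylidene carbene: tert-butyl (3S)-4-methyl-3-{[(2S)-14-[4-(benzyloxy)phenyl]tetradecan-2-yl]oxy}pent-4-enoate with a divalent terminal carbon C5 | C[C@H](O[C@@H](CC(=O)OC(C)(C)C)C(C)=[C])CCCCCCCCCCCCc1ccc(OCc2ccccc2)cc1 | intermediate
21 | tert-butyl 2-[(2S,5S)-5-{12-[4-(benzyloxy)phenyl]dodecyl}-3,5-dimethyl-2,5-dihydrofuran-2-yl]acetate | C[C@]1(CCCCCCCCCCCCc2ccc(OCc3ccccc3)cc2)C=C(C)[C@H](CC(=O)OC(C)(C)C)O1 | intermediate
22 | (3aS,5S,6R,6aR)-5-{12-[4-(benzyloxy)phenyl]dodecyl}-6-iodo-5,6a-dimethyltetrahydrofuro[3,2-b]furan-2(3H)-one | C[C@]1(CCCCCCCCCCCCc2ccc(OCc3ccccc3)cc2)[C@@H](I)[C@]2(C)OC(=O)C[C@@H]2O1 | intermediate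
23 | (3aS,5S,6aS)-5-{12-[4-(benzyloxy)phenyl]dodecyl}-5,6a-dimethyltetrahydrofuro[3,2-b]furan-2(3H)-one | C[C@]1(CCCCCCCCCCCCc2ccc(OCc3ccccc3)cc2)C[C@]2(C)OC(=O)C[C@@H]2O1 | intermediate
24 | plakortone N, (3aS,5S,6aS)-5-[12-(4-hydroxyphenyl)dodecyl]-5,6a-dimethyltetrahydrofuro[3,2-b]furan-2(3H)-one | C[C@]1(CCCCCCCCCCCCc2ccc(O)cc2)C[C@]2(C)OC(=O)C[C@@H]2O1 | target

**Step count and risks**

Total step count: 11. Longest linear sequence: 11 steps (1 → 24).

Steps most likely to fail:

Step 8 (key step). What may go wrong: enolisation of the ketone toward C3a by the basic reagent before addition (loss of the C3a configuration), ring closure of the intermediate alkoxide onto the ester, or 1,2-shift of the carbene instead of insertion. The fallback replaces the free carbene by a rhodium carbenoid under neutral conditions and sets out from 15. Cleavage of the auxiliary with LiOH/H2O2 (THF/H2O, 0 °C) would give the succinic half-ester acid F1. Activation with isobutyl chloroformate/N-methylmorpholine and treatment with CH2N2 would give the diazoketone F2. With Rh2(OAc)4 (cat., CH2Cl2, rt) the carbenoid should insert into the same tertiary alpha-oxy C–H bond with retention (1,5 C–H insertion of a diazoketone next to an ether oxygen) to give the oxolan-3-one F3. MeMgBr with CeCl3 (THF, −78 °C) should add anti to the C2 side chain to give the tertiary alcohol F4, and TFA in CH2Cl2 would cleave the tert-butyl ester and lactonise; the fallback comes back to the route at 23.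

Step 9. What may go wrong: slow loss of the tert-butyl group from the lactonium ion, so that the acid formed ionises the tertiary allylic ether of the dihydrofuran (ring opening and scrambling at C5) before ring B closes. The fallback sets out from 21 and avoids both the iodonium ion and free acid. TMSOTf/2,6-lutidine (CH2Cl2, 0 °C, then water) would convert the tert-butyl ester into the dihydrofuranylacetic acid F5. A hydrogen-atom-transfer hydrolactonisation (Co(salen) with divalent cobalt, N-fluoro-2,4,6-trimethylpyridinium triflate, PhSiH3, rt) should then deliver hydrogen to C6 and let the carboxylic acid capture the oxidised tertiary C6a centre on the face of its tether. This comes back to the route at 23, so that step 10 is not needed.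

Step 5. What may go wrong: decomposition of the hindered glycolate enolate before it is alkylated by the bromo ester, or poor facial selectivity. The fallback sets out from 12 and uses a faster electrophile, with the carboxyl group unmasked later. Alkylation of the same sodium enolate with allyl iodide (NaN(SiMe3)2, THF, −78 °C) would give the allylated imide F6. Ozonolysis (O3, CH2Cl2, −78 °C, then PPh3) would give the aldehyde F7 and Pinnick oxidation (NaClO2, NaH2PO4, 2-methylbut-2-ene) the acid F8. Esterification with tert-butyl 2,2,2-trichloroacetimidate (cat. BF3·OEt2) comes back to the route at 15.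

**Further compounds**

F1 | step 8 | (2S)-4-(tert-butoxy)-4-oxo-2-{[(2S)-14-[4-(benzyloxy)phenyl]tetradecan-2-yl]oxy}butanoic acid | C[C@H](O[C@@H](CC(=O)OC(C)(C)C)C(=O)O)CCCCCCCCCCCCc1ccc(OCc2ccccc2)cc1
F2 | step 8 | tert-butyl (3S)-5-diazo-4-oxo-3-{[(2S)-14-[4-(benzyloxy)phenyl]tetradecan-2-yl]oxy}pentanoate | C[C@H](O[C@@H](CC(=O)OC(C)(C)C)C(=O)C=[N+]=[N-])CCCCCCCCCCCCc1ccc(OCc2ccccc2)cc1
F3 | step 8 | tert-butyl 2-[(2S,5S)-5-{12-[4-(benzyloxy)phenyl]dodecyl}-5-methyl-3-oxooxolan-2-yl]acetate | C[C@]1(CCCCCCCCCCCCc2ccc(OCc3ccccc3)cc2)CC(=O)[C@H](CC(=O)OC(C)(C)C)O1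
F4 | step 8 | tert-butyl 2-[(2S,3S,5S)-5-{12-[4-(benzyloxy)phenyl]dodecyl}-3-hydroxy-3,5-dimethyloxolan-2-yl]acetate | C[C@]1(CCCCCCCCCCCCc2ccc(OCc3ccccc3)cc2)C[C@](C)(O)[C@H](CC(=O)OC(C)(C)C)O1
F5 | step 9 | 2-[(2S,5S)-5-{12-[4-(benzyloxy)phenyl]dodecyl}-3,5-dimethyl-2,5-dihydrofuran-2-yl]acetic acid | C[C@]1(CCCCCCCCCCCCc2ccc(OCc3ccccc3)cc2)C=C(C)[C@H](CC(=O)O)O1
F6 | step 5 | (4R)-4-benzyl-3-[(2S)-2-{[(2S)-14-[4-(benzyloxy)phenyl]tetradecan-2-yl]oxy}pent-4-enoyl]-1,3-oxazolidin-2-one | C[C@H](O[C@@H](CC=C)C(=O)N1[C@H](Cc2ccccc2)COC1=O)CCCCCCCCCCCCc1ccc(OCc2ccccc2)cc1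
F7 | step 5 | (4R)-4-benzyl-3-[(2S)-2-{[(2S)-14-[4-(benzyloxy)phenyl]tetradecan-2-yl]oxy}-4-oxobutanoyl]-1,3-oxazolidin-2-one | C[C@H](O[C@@H](CC=O)C(=O)N1[C@H](Cc2ccccc2)COC1=O)CCCCCCCCCCCCc1ccc(OCc2ccccc2)cc1
F8 | step 5 | (3S)-4-[(4R)-4-benzyl-2-oxo-1,3-oxazolidin-3-yl]-3-{[(2S)-14-[4-(benzyloxy)phenyl]tetradecan-2-yl]oxy}-4-oxobutanoic acid | C[C@H](O[C@@H](CC(=O)O)C(=O)N1[C@H](Cc2ccccc2)COC1=O)CCCCCCCCCCCCc1ccc(OCc2ccccc2)cc1
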